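**Strategy.** Everything rests on the O1–C2 bond of ring A, the central dihydrobenzofuran. C2(A) is a benzylic carbon that carries a 4-oxygenated aryl group and is bonded to the ring A phenol oxygen, so it is made from an unfunctionalised 4-methoxybenzylic CH2. Quinone-mediated anodic oxidation gives the cation, the ortho phenol traps it, and ring A closes with C2 set trans to C3 in one operation. The precursor is an (S)-1,1-diaryl-2-(4-methoxyphenyl)ethane whose two aryl groups carry the free phenol and two nitrile handles. These become C3 of ring B (styryl-bearing) and ring C (dimethoxyphenyl-bearing), which are closed together by sulfur-ylide [4+1] annulation.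

Key step: step 9

Labels: ring A is the central dihydrobenzofuran (O1, C2, C3, C3a–C7a); ring B is the dihydrobenzofuran on C4(A) that carries the styryl group; ring C is the dihydrobenzofuran fused to the aryl group on C3(A).

Assumption: the sense of induction in step 19 is taken by analogy (the (2R,5R)-thiolane ylide, from its sense in ylide epoxidation, for 2R,3R rings); if it is reversed, the antipodal sulfide is used. In step 8 the Josiphos enantiomer is chosen to deliver 14.

Step 1
Reactants: 1 3-hydroxy-5-methoxybenzonitrile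
Product: 2 3-cyano-5-methoxyphenyl acetate
Conditions: Ac2O, pyridine, DMAP (cat.), CH2Cl2, 0 °C → rt
Reagents that add atoms: acetic anhydride CC(=O)OC(C)=O
Why: O-acetylation (nucleophilic acyl substitution) turns the phenol into a weak donor, so that the methoxy group alone directs the next substitution.

Step 2
Reactants: 2 3-cyano-5-methoxyphenyl acetate
Product: 3 3-cyano-2-iodo-5-methoxyphenyl acetate
Conditions: NIS, TfOH (cat.), MeCN, 0 °C → rt
Reagents that add atoms: N-iodosuccinimide O=C1CCC(=O)N1I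
Why: Electrophilic aromatic iodination should occur para to the methoxy group, the only strong donor left, which is the position between the acetoxy and cyano groups.

Step 3
Reactants: 4 4-methoxybenzaldehyde
Product: 5 1-(2,2-dibromoethenyl)-4-methoxybenzene
Conditions: CBr4, PPh3, CH2Cl2, 0 °C
Reagents that add atoms: carbon tetrabromide BrC(Br)(Br)Br
Why: Dibromo-olefination of an aromatic aldehyde with the CBr4/PPh3 ylide (first stage of the Corey–Fuchs sequence) is routine.

Step 4
Reactants: 5 1-(2,2-dibromoethenyl)-4-methoxybenzene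
Product: 7 2,2'-[2-(4-methoxyphenyl)ethene-1,1-diyl]bis(4,4,5,5-tetramethyl-1,3,2-dioxaborolane), via vinylidene lithium carbenoid 6 (not isolated)
Conditions: n-BuLi (1.05 equiv), THF/Et2O, −110 °C; B2pin2, −110 °C → rt
Reagents that add atoms: bis(pinacolato)diboron CC1(C)OB(OC1(C)C)B1OC(C)(C)C(C)(C)O1
Why: Br–Li exchange gives a carbenoid that forms an ate complex with the diboron and undergoes 1,2-boryl migration with loss of bromide (carbenoid gem-diborylation), and trapping at −110 °C should outrun the Fritsch–Buttenberg–Wiechell rearrangement.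

Step 5
Reactants: 3 3-cyano-2-iodo-5-methoxyphenyl acetate; 7 2,2'-[2-(4-methoxyphenyl)ethene-1,1-diyl]bis(4,4,5,5-tetramethyl-1,3,2-dioxaborolane)
Product: 9 3-hydroxy-5-methoxy-2-[(E)-2-(4-methoxyphenyl)-1-(4,4,5,5-tetramethyl-1,3,2-dioxaborolan-2-yl)ethenyl]benzonitrile, via 3-hydroxy-2-iodo-5-methoxybenzonitrile 8 (not isolated)
Conditions: Pd[P(t-Bu)3]2 (5 mol%), 3 M aq KOH, THF, rt
Reagents that add atoms: none
Why: Aqueous KOH first saponifies the aryl acetate, and the Suzuki–Miyaura coupling then takes place only at the less hindered boryl group trans to the anisyl ring, which fixes the E geometry of the remaining alkenylboronate.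

Step 6
Reactants: 10 2-bromo-4,6-dimethoxybenzaldehyde
Product: 12 2-bromo-4,6-dimethoxybenzonitrile, via aldoxime 11 (not isolated)
Conditions: NH2OH·HCl, pyridine, EtOH, rt; then Ac2O, 100 °C
Reagents that add atoms: hydroxylamine hydrochloride NO.Cl
Why: Oxime formation followed by dehydration with acetic anhydride is the standard aldehyde-to-nitrile conversion and leaves the aryl bromide untouched.

Step 7
Reactants: 9 3-hydroxy-5-methoxy-2-[(E)-2-(4-methoxyphenyl)-1-(4,4,5,5-tetramethyl-1,3,2-dioxaborolan-2-yl)ethenyl]benzonitrile; 12 2-bromo-4,6-dimethoxybenzonitrile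
Product: 13 2-[(E)-1-(2-cyano-6-hydroxy-4-methoxyphenyl)-2-(4-methoxyphenyl)ethenyl]-4,6-dimethoxybenzonitrile
Conditions: Pd2(dba)3 (2.5 mol%), SPhos (10 mol%), K3PO4, dioxane/H2O, 80 °C
Reagents that add atoms: none
Why: A second Suzuki–Miyaura coupling with a bulky electron-rich phosphine replaces the remaining boryl group with retention of alkene geometry, which should give a single isomer of the triarylethylene.

Step 8
Reactants: 13 2-[(E)-1-(2-cyano-6-hydroxy-4-methoxyphenyl)-2-(4-methoxyphenyl)ethenyl]-4,6-dimethoxybenzonitrile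
Product: 14 2-[(1S)-1-(2-cyano-6-hydroxy-4-methoxyphenyl)-2-(4-methoxyphenyl)ethyl]-4,6-dimethoxybenzonitrile
Conditions: [Rh(nbd)2]BF4 (5 mol%), Josiphos SL-J001 (6 mol%, enantiomer giving the S centre), H2 (30 bar), Et3N (1 equiv), MeOH/CH2Cl2, 40 °C
Reagents that add atoms: none
Why: Hydroxyl-directed asymmetric hydrogenation of a 1,1-diarylalkene, in which the ortho phenol(ate) binds rhodium and hydrogen is delivered to one face of the C=C bond under control of the chiral bisphosphine, should set the diarylmethine centre (the later C3 of ring A) as S.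

Step 9
Reactants: 14 2-[(1S)-1-(2-cyano-6-hydroxy-4-methoxyphenyl)-2-(4-methoxyphenyl)ethyl]-4,6-dimethoxybenzonitrile
Product: 15 (2S,3S)-3-(2-cyano-3,5-dimethoxyphenyl)-6-methoxy-2-(4-methoxyphenyl)-2,3-dihydro-1-benzofuran-4-carbonitrile
Conditions: DDQ (20 mol%), n-Bu4NPF6 (0.1 M), CH2Cl2/HFIP (4:1), graphite anode, Pt cathode, undivided cell, constant current, about 2 F/mol, 0 °C
Reagents that add atoms: none
Why: Anodically regenerated DDQ removes hydride from the 4-methoxybenzylic CH2 of 14 (the reduced quinone is reoxidised at the anode while protons are reduced to H2 at the cathode), and the anisyl-stabilised cation is captured by the ortho phenol oxygen to form O1–C2. The closest known reaction type is quinone-mediated oxidative C–H etherification of 4-methoxybenzylic positions, as in the oxidative cyclisation of ortho-hydroxy 1,3-diarylpropanes to flavans. Ring A closes by a polar, formally 5-exo-trig attack of the phenol oxygen on the trigonal cationic carbon, whose quinoid C=C bond to the anisyl ring lies outside the new ring. The new stereocentre C2 is controlled by the existing C3 centre: the cyanodimethoxyphenyl group on C3 shields one face of the planar cation, and because ionisation at C2 is reversible under the mildly acidic conditions the 2,3-trans isomer (2S,3S) is also the thermodynamic outcome. The step needs site selectivity for the CH2 over the doubly benzylic C3–H and over the arenes, which is secured by carrying both carbonyl-level handles as ortho nitriles (they cannot trap the cation, they make ring A and the C3 aryl harder to oxidise and the C3–H less hydridic) and by working at the potential of the mediator, not of the substrate. It also needs the reaction to stop at the dihydrobenzofuran, which is addressed by limiting the charge and by the electron-poor ring A oxygen, which makes the new C2–H bond less hydridic than an ordinary benzylic ether.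

Step 10
Reactants: 15 (2S,3S)-3-(2-cyano-3,5-dimethoxyphenyl)-6-methoxy-2-(4-methoxyphenyl)-2,3-dihydro-1-benzofuran-4-carbonitrile
Product: 17 (2S,3S)-3-(2-formyl-3,5-dimethoxyphenyl)-6-methoxy-2-(4-methoxyphenyl)-2,3-dihydro-1-benzofuran-4-carbaldehyde, via bis(aldimine) 16 (not isolated)
Conditions: DIBAL-H (2.6 equiv), CH2Cl2, −78 → −20 °C; then 1 M HCl, 0 °C
Reagents that add atoms: water O
Why: Each nitrile takes up one hydride to give an N-aluminio aldimine that is not reduced further and is hydrolysed to the aldehyde on work-up (nitrile half-reduction), and the non-basic reagent leaves C2 and C3 untouched.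

Step 11
Reactants: 18 2-bromo-3,5-dimethoxybenzaldehyde; 19 diethyl (3,4-dimethoxybenzyl)phosphonate
Product: 20 2-bromo-1-[(E)-2-(3,4-dimethoxyphenyl)ethenyl]-3,5-dimethoxybenzene
Conditions: KOt-Bu, THF, 0 °C → rt
Reagents that add atoms: none
Why: Horner–Wadsworth–Emmons olefination of an aromatic aldehyde with a benzylic phosphonate gives the E-stilbene, so the styryl group of ring B is in place before the fragment is joined.

Step 12
Reactants: 17 (2S,3S)-3-(2-formyl-3,5-dimethoxyphenyl)-6-methoxy-2-(4-methoxyphenyl)-2,3-dihydro-1-benzofuran-4-carbaldehyde; 20 2-bromo-1-[(E)-2-(3,4-dimethoxyphenyl)ethenyl]-3,5-dimethoxybenzene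
Product: 22 (2S,3S)-4-{[2-((E)-3,4-dimethoxystyryl)-4,6-dimethoxyphenyl](hydroxy)methyl}-3-(2-formyl-3,5-dimethoxyphenyl)-6-methoxy-2-(4-methoxyphenyl)-2,3-dihydro-1-benzofuran (carbinol epimers), via aryllithium 21 (not isolated)
Conditions: 20, n-BuLi (1.0 equiv), THF, −78 °C; then 17 (1.05 equiv of 21 per 17), −78 °C; aq NH4Cl
Reagents that add atoms: none
Why: Br–Li exchange and 1,2-addition of the 2,6-disubstituted aryllithium at −78 °C should take place at the ring A aldehyde, which has one ortho substituent and no conjugated methoxy donors, in preference to the doubly flanked and ortho/para-methoxy-deactivated aldehyde of the other ring, and the new carbinol centre is unselective but is removed in step 14.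

Step 13
Reactants: 22 the hydroxy aldehyde from step 12; 23 1-bromo-3,5-dimethoxybenzene
Product: 25 (2S,3S)-4-{[2-((E)-3,4-dimethoxystyryl)-4,6-dimethoxyphenyl](hydroxy)methyl}-3-{2-[(3,5-dimethoxyphenyl)(hydroxy)methyl]-3,5-dimethoxyphenyl}-6-methoxy-2-(4-methoxyphenyl)-2,3-dihydro-1-benzofuran (carbinol epimers), via 3,5-dimethoxyphenylmagnesium bromide 24 (not isolated)
Conditions: 23, Mg, I2 (cat.), THF, 50 °C; then 22 (3 equiv of 24), −40 → 0 °C; aq NH4Cl
Reagents that add atoms: none
Why: Grignard addition of the unhindered aryl nucleophile to the remaining aldehyde proceeds after the free hydroxyl has consumed one equivalent, and the new carbinol centre is again of no consequence.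

Step 14
Reactants: 25 the diol from step 13
Product: 26 (2S,3S)-4-[2-((E)-3,4-dimethoxystyryl)-4,6-dimethoxybenzoyl]-3-[2-(3,5-dimethoxybenzoyl)-3,5-dimethoxyphenyl]-6-methoxy-2-(4-methoxyphenyl)-2,3-dihydro-1-benzofuran
Conditions: Dess–Martin periodinane (3 equiv), pyridine, CH2Cl2, 0 °C → rt
Reagents that add atoms: none
Why: Dess–Martin oxidation converts both benzhydrols into diaryl ketones under buffered conditions that do not ionise the electron-rich carbinols.

Step 15
Reactants: 26 the diketone from step 14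
Product: 27 (2S,3S)-4-[2-((E)-3,4-dimethoxystyryl)-6-hydroxy-4-methoxybenzoyl]-3-[2-(3,5-dimethoxybenzoyl)-3-hydroxy-5-methoxyphenyl]-6-methoxy-2-(4-methoxyphenyl)-2,3-dihydro-1-benzofuran
Conditions: BCl3 (3 equiv), CH2Cl2, −78 → 0 °C; aq NaHCO3
Reagents that add atoms: none
Why: Chelation-controlled demethylation, in which boron bridges each ketone oxygen and the one methoxy group ortho to it, should cleave only these two of the ten methyl ethers and so free the two oxygens that become O1 of rings B and C.

Step 16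
Reactants: 27 the bis(o-hydroxyaryl) diketone from step 15
Product: 28 the corresponding bis(o-hydroxybenzhydrol) (tetraol; carbinol epimers)
Conditions: NaBH4 (excess), THF/MeOH, 0 °C → rt; pH 7 buffer; used crude
Reagents that add atoms: none
Why: Borohydride reduction of the two diaryl ketones gives the o-hydroxybenzhydrols, whose carbinol configurations are irrelevant because both carbons become planar in step 19.

Step 17
Reactants: 28 the tetraol from step 16
Product: 29 the bis(aryl tert-butyl carbonate) of 28 with both benzhydrol hydroxyls free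
Conditions: Boc2O (2.2 equiv), i-Pr2NEt, DMAP (5 mol%), CH2Cl2, −20 → 0 °C
Reagents that add atoms: di-tert-butyl dicarbonate CC(C)(C)OC(=O)OC(=O)OC(C)(C)C
Why: The phenols are acylated far faster than the hindered secondary alcohols (chemoselective carbonate formation), which gives latent o-quinone methides that can be unmasked by base alone, without the acid that would trigger cation–alkene or Friedel–Crafts cyclisation.

Step 18
Reactants: 30 4-methoxybenzyl chloride
Product: 31 (2R,5R)-1-(4-methoxybenzyl)-2,5-dimethylthiolan-1-ium tetrafluoroborate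
Conditions: (2R,5R)-2,5-dimethylthiolane, NaBF4, CH2Cl2/H2O, rt
Reagents that add atoms: (2R,5R)-2,5-dimethylthiolane C[C@@H]1CC[C@@H](C)S1; sodium tetrafluoroborate [Na+].F[B-](F)(F)F
Why: S-Alkylation of the C2-symmetric sulfide by the reactive benzylic chloride with anion exchange gives the sulfonium salt, in which sulfur is not a stereocentre.

Step 19
Reactants: 29 the bis(aryl carbonate) from step 17; 31 (2R,5R)-1-(4-methoxybenzyl)-2,5-dimethylthiolan-1-ium tetrafluoroborate
Product: 34 deca-O-methyl ether of 35 [ring A (2S,3S); rings B/C (2R,3R); E-alkene], via sulfonium ylide 32 (not isolated), via bis(o-quinone methide) 33 (not isolated)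
Conditions: 31 (3 equiv), KHMDS (5.5 equiv), THF, −78 → 0 °C
Reagents that add atoms: none
Why: Base-triggered carbonate transfer from each phenol to the neighbouring benzhydrol oxygen and 1,4-elimination unmask both o-quinone methides, each of which undergoes sulfur-ylide [4+1] annulation (conjugate addition of the ylide at the exocyclic carbon, then SN2 closure by the phenoxide with loss of the sulfide), the chiral sulfonium ylide fixing C2 and the anti-selective addition placing C3 trans, so that rings B and C should both form as 2R,3R.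

Step 20
Reactants: 34 deca-O-methyl ether of 35
Product: 35 CNP0099535.1
Conditions: BBr3 (25 equiv), CH2Cl2, −78 → 0 °C; MeOH, then H2O
Reagents that add atoms: none
Why: Exhaustive Lewis-acid ether cleavage removes all ten methyl groups, and since the three trans dihydrobenzofurans are the thermodynamic isomers any reversible ionisation at C2 should not change the configuration.

**Compound list**

1 | 3-hydroxy-5-methoxybenzonitrile | N#Cc1cc(O)cc(OC)c1 | starting material
2 | 3-cyano-5-methoxyphenyl acetate | CC(=O)Oc1cc(OC)cc(C#N)c1 | intermediate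
3 | 3-cyano-2-iodo-5-methoxyphenyl acetate | CC(=O)Oc1cc(OC)cc(C#N)c1I | intermediate
4 | 4-methoxybenzaldehyde | COc1ccc(C=O)cc1 | starting material
5 | 1-(2,2-dibromoethenyl)-4-methoxybenzene | COc1ccc(C=C(Br)Br)cc1 | intermediate
6 | [1-bromo-2-(4-methoxyphenyl)ethenyl]lithium (vinylidene carbenoid) | COc1ccc(C=C([Li])Br)cc1 | intermediate
7 | 2,2'-[2-(4-methoxyphenyl)ethene-1,1-diyl]bis(4,4,5,5-tetramethyl-1,3,2-dioxaborolane) | COc1ccc(C=C(B2OC(C)(C)C(C)(C)O2)B2OC(C)(C)C(C)(C)O2)cc1 | intermediate
8 | 3-hydroxy-2-iodo-5-methoxybenzonitrile (formed as its potassium phenoxide) | N#Cc1cc(OC)cc(O)c1I | intermediate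
9 | 3-hydroxy-5-methoxy-2-[(E)-2-(4-methoxyphenyl)-1-(4,4,5,5-tetramethyl-1,3,2-dioxaborolan-2-yl)ethenyl]benzonitrile | N#Cc1cc(OC)cc(O)c1/C(=C/c1ccc(OC)cc1)B1OC(C)(C)C(C)(C)O1 | intermediate
10 | 2-bromo-4,6-dimethoxybenzaldehyde | COc1cc(Br)c(C=O)c(OC)c1 | starting material
11 | 2-bromo-4,6-dimethoxybenzaldehyde oxime | COc1cc(Br)c(C=NO)c(OC)c1 | intermediate
12 | 2-bromo-4,6-dimethoxybenzonitrile | COc1cc(Br)c(C#N)c(OC)c1 | intermediate
13 | 2-[(E)-1-(2-cyano-6-hydroxy-4-methoxyphenyl)-2-(4-methoxyphenyl)ethenyl]-4,6-dimethoxybenzonitrile | N#Cc1cc(OC)cc(O)c1/C(=C/c1ccc(OC)cc1)c1cc(OC)cc(OC)c1C#N | intermediate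
14 | 2-[(1S)-1-(2-cyano-6-hydroxy-4-methoxyphenyl)-2-(4-methoxyphenyl)ethyl]-4,6-dimethoxybenzonitrile (key-step precursor) | N#Cc1cc(OC)cc(O)c1[C@@H](Cc1ccc(OC)cc1)c1cc(OC)cc(OC)c1C#N | intermediate
15 | (2S,3S)-3-(2-cyano-3,5-dimethoxyphenyl)-6-methoxy-2-(4-methoxyphenyl)-2,3-dihydro-1-benzofuran-4-carbonitrile (key-step product, trans) | COc1ccc([C@H]2Oc3cc(OC)cc(C#N)c3[C@@H]2c2cc(OC)cc(OC)c2C#N)cc1 | intermediate
16 | bis(N–H aldimine) of 17, ring A (2S,3S) | COc1ccc([C@H]2Oc3cc(OC)cc(C=N)c3[C@@H]2c2cc(OC)cc(OC)c2C=N)cc1 | intermediate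
17 | (2S,3S)-3-(2-formyl-3,5-dimethoxyphenyl)-6-methoxy-2-(4-methoxyphenyl)-2,3-dihydro-1-benzofuran-4-carbaldehyde | COc1ccc([C@H]2Oc3cc(OC)cc(C=O)c3[C@@H]2c2cc(OC)cc(OC)c2C=O)cc1 | intermediate
18 | 2-bromo-3,5-dimethoxybenzaldehyde | COc1cc(C=O)c(Br)c(OC)c1 | starting material
19 | diethyl (3,4-dimethoxybenzyl)phosphonate | CCOP(=O)(Cc1ccc(OC)c(OC)c1)OCC | starting material
20 | 2-bromo-1-[(E)-2-(3,4-dimethoxyphenyl)ethenyl]-3,5-dimethoxybenzene | COc1cc(OC)c(Br)c(/C=C/c2ccc(OC)c(OC)c2)c1 | intermediate
21 | {2-[(E)-2-(3,4-dimethoxyphenyl)ethenyl]-4,6-dimethoxyphenyl}lithium | COc1cc(OC)c([Li])c(/C=C/c2ccc(OC)c(OC)c2)c1 | intermediate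
22 | hydroxy aldehyde: ring A (2S,3S) dihydrobenzofuran with CH(OH)-[2-((E)-3,4-dimethoxystyryl)-4,6-dimethoxyphenyl] on C4 and 2-formyl-3,5-dimethoxyphenyl on C3 (carbinol epimers) | COc1ccc([C@H]2Oc3cc(OC)cc(C(O)c4c(OC)cc(OC)cc4/C=C/c4ccc(OC)c(OC)c4)c3[C@@H]2c2cc(OC)cc(OC)c2C=O)cc1 | intermediate
23 | 1-bromo-3,5-dimethoxybenzene | COc1cc(Br)cc(OC)c1 | starting material
24 | 3,5-dimethoxyphenylmagnesium bromide | COc1cc(OC)cc([Mg]Br)c1 | intermediate
25 | diol: as 22 with the formyl group replaced by CH(OH)-(3,5-dimethoxyphenyl) (carbinol epimers) | COc1ccc([C@H]2Oc3cc(OC)cc(C(O)c4c(OC)cc(OC)cc4/C=C/c4ccc(OC)c(OC)c4)c3[C@@H]2c2cc(OC)cc(OC)c2C(O)c2cc(OC)cc(OC)c2)cc1 | intermediate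
26 | diketone: (2S,3S)-4-[2-((E)-3,4-dimethoxystyryl)-4,6-dimethoxybenzoyl]-3-[2-(3,5-dimethoxybenzoyl)-3,5-dimethoxyphenyl]-6-methoxy-2-(4-methoxyphenyl)-2,3-dihydro-1-benzofuran | COc1ccc([C@H]2Oc3cc(OC)cc(C(=O)c4c(OC)cc(OC)cc4/C=C/c4ccc(OC)c(OC)c4)c3[C@@H]2c2cc(OC)cc(OC)c2C(=O)c2cc(OC)cc(OC)c2)cc1 | intermediate
27 | bis(o-hydroxyaryl) diketone: 26 with the methoxy group ortho to each ketone replaced by OH | COc1ccc([C@H]2Oc3cc(OC)cc(C(=O)c4c(O)cc(OC)cc4/C=C/c4ccc(OC)c(OC)c4)c3[C@@H]2c2cc(OC)cc(O)c2C(=O)c2cc(OC)cc(OC)c2)cc1 | intermediate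
28 | tetraol: 27 with both ketones reduced to CH(OH) (carbinol epimers) | COc1ccc([C@H]2Oc3cc(OC)cc(C(O)c4c(O)cc(OC)cc4/C=C/c4ccc(OC)c(OC)c4)c3[C@@H]2c2cc(OC)cc(O)c2C(O)c2cc(OC)cc(OC)c2)cc1 | intermediate
29 | bis(aryl tert-butyl carbonate) of 28, benzhydrol OH groups free | COc1ccc([C@H]2Oc3cc(OC)cc(C(O)c4c(OC(=O)OC(C)(C)C)cc(OC)cc4/C=C/c4ccc(OC)c(OC)c4)c3[C@@H]2c2cc(OC)cc(OC(=O)OC(C)(C)C)c2C(O)c2cc(OC)cc(OC)c2)cc1 | intermediate
30 | 4-methoxybenzyl chloride | COc1ccc(CCl)cc1 | starting material
31 | (2R,5R)-1-(4-methoxybenzyl)-2,5-dimethylthiolan-1-ium tetrafluoroborate | C[C@@H]1CC[C@@H](C)[S+]1Cc1ccc(OC)cc1.F[B-](F)(F)F | intermediate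
32 | (2R,5R)-2,5-dimethylthiolanium 4-methoxybenzylide (sulfonium ylide) | C[C@@H]1CC[C@@H](C)[S+]1[CH-]c1ccc(OC)cc1 | intermediate
33 | bis(o-quinone methide) from 29, ring A (2S,3S) | COc1ccc([C@H]2Oc3cc(OC)cc(C=C4C(=O)C=C(OC)C=C4/C=C/c4ccc(OC)c(OC)c4)c3[C@@H]2C2=CC(OC)=CC(=O)C2=Cc2cc(OC)cc(OC)c2)cc1 | intermediate
34 | deca-O-methyl ether of 35: ring A (2S,3S), ring B (2R,3R), ring C (2R,3R), E-alkene | COc1ccc([C@H]2Oc3cc(OC)cc([C@@H]4c5c(/C=C/c6ccc(OC)c(OC)c6)cc(OC)cc5O[C@H]4c4ccc(OC)cc4)c3[C@@H]2c2cc(OC)cc3c2[C@@H](c2cc(OC)cc(OC)c2)[C@H](c2ccc(OC)cc2)O3)cc1 | intermediate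
35 | CNP0099535.1: ring A (2S,3S), ring B (2R,3R), ring C (2R,3R), all trans, E-3,4-dihydroxystyryl on C4 of ring B | Oc1ccc([C@H]2Oc3cc(O)cc([C@@H]4c5c(/C=C/c6ccc(O)c(O)c6)cc(O)cc5O[C@H]4c4ccc(O)cc4)c3[C@@H]2c2cc(O)cc3c2[C@@H](c2cc(O)cc(O)c2)[C@H](c2ccc(O)cc2)O3)cc1 | target

**Step count.** Total: 20 steps. Longest linear sequence: 15 steps (steps 1, 2, 5, 7, 8, 9, 10, 12, 13, 14, 15, 16, 17, 19, 20).

**Steps most likely to fail**

Step 19. The double annulation may suffer from substrate-directed facial bias at either o-quinone methide overriding the reagent, or from intermolecular consumption of the quinone methides before the ylide adds. The fallback replaces the ylide by catalyst-controlled carbene C–H insertion; it sets out from 27 and comes back at 34. Both phenols of 27 are alkylated with 30 (K2CO3, DMF) to give the bis(4-methoxybenzyl) ether F1. Hydrazine hydrate with acetic acid in ethanol converts both ketones into the bis(hydrazone) F2. Oxidation with MnO2 gives the bis(diaryldiazomethane) F3, which is treated without isolation with Rh2(R-PTAD)4 (or its antipode, whichever gives 3R). Each donor/donor rhodium carbene inserts into the neighbouring ArO–CH2 bond, which should give the bis(2,3-cis-dihydrobenzofuran) F4 with C3 of rings B and C set by the catalyst. Catalytic trifluoroacetic acid then epimerises C2 of both new rings through reversible benzylic ionisation to the trans isomers, which is 34.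

Step 9. The electrolysis may over-oxidise the product to the benzofuran, abstract hydride at C3, or lose a proton from the cation to give the alkene and so erode the C3 configuration. The fallback replaces hydride abstraction by radical halogenation and displacement; it sets out from 14 and comes back at 15. The phenol is silylated (TBSCl, imidazole) to give the tert-butyldimethylsilyl ether F5. Wohl–Ziegler bromination (NBS, AIBN, PhCF3, 80 °C) at the electron-rich 4-methoxybenzylic CH2 gives the benzylic bromide F6 as C2 epimers. TBAF in THF frees the phenoxide, which displaces the bromide and closes ring A to 15, trans by the same thermodynamic preference.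

Step 8. The congested trisubstituted alkene may hydrogenate slowly or with poor facial discrimination. The fallback gives up asymmetric catalysis for resolution; it sets out from 13 and comes back at 14. Hydroxyl-directed hydrogenation with the achiral catalyst [Ir(cod)(PCy3)(py)]PF6 gives the racemic triarylethane F7, which is resolved by preparative chromatography on a chiral stationary phase; the S enantiomer is 14.

Further compounds
F1 | step 19 | bis(4-methoxybenzyl) ether of 27 | COc1ccc([C@H]2Oc3cc(OC)cc(C(=O)c4c(OCc5ccc(OC)cc5)cc(OC)cc4/C=C/c4ccc(OC)c(OC)c4)c3[C@@H]2c2cc(OC)cc(OCc3ccc(OC)cc3)c2C(=O)c2cc(OC)cc(OC)c2)cc1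
F2 | step 19 | bis(hydrazone) of F1 | COc1ccc([C@H]2Oc3cc(OC)cc(C(=NN)c4c(OCc5ccc(OC)cc5)cc(OC)cc4/C=C/c4ccc(OC)c(OC)c4)c3[C@@H]2c2cc(OC)cc(OCc3ccc(OC)cc3)c2C(=NN)c2cc(OC)cc(OC)c2)cc1
F3 | step 19 | bis(diaryldiazomethane) from F2 | COc1ccc([C@H]2Oc3cc(OC)cc(C(=[N+]=[N-])c4c(OCc5ccc(OC)cc5)cc(OC)cc4/C=C/c4ccc(OC)c(OC)c4)c3[C@@H]2c2cc(OC)cc(OCc3ccc(OC)cc3)c2C(=[N+]=[N-])c2cc(OC)cc(OC)c2)cc1
F4 | step 19 | C2 epimer of 34 in rings B and C (both new rings 2,3-cis) | COc1ccc([C@H]2Oc3cc(OC)cc([C@@H]4c5c(/C=C/c6ccc(OC)c(OC)c6)cc(OC)cc5O[C@@H]4c4ccc(OC)cc4)c3[C@@H]2c2cc(OC)cc3c2[C@@H](c2cc(OC)cc(OC)c2)[C@@H](c2ccc(OC)cc2)O3)cc1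
F5 | step 9 | tert-butyldimethylsilyl ether of 14 | CC(C)(C)[Si](C)(C)Oc1cc(OC)cc(C#N)c1[C@@H](Cc1ccc(OC)cc1)c1cc(OC)cc(OC)c1C#N
F6 | step 9 | benzylic bromide of F5 (C2 epimers) | CC(C)(C)[Si](C)(C)Oc1cc(OC)cc(C#N)c1[C@@H](C(Br)c1ccc(OC)cc1)c1cc(OC)cc(OC)c1C#N
F7 | step 8 | racemic 14 | N#Cc1cc(OC)cc(O)c1C(Cc1ccc(OC)cc1)c1cc(OC)cc(OC)c1C#N
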